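**Retrosynthetic overview**
- Late stage: the O15 methyl succinate and O19 isovalerate are put on a 15,19-diol; the 13E allylic alcohol comes from a terminal alkyne (Negishi carboalumination, formaldehyde); C17 comes from a C7=C8 enol triflate; C18 and C19 come from a C4 ketone.
- Key disconnection: ring B is a cyclohexene whose C7=C8 double bond lies between C6 and C9 (a Diels–Alder retron). It is cut at C5–C6 and C9–C10 (quaternary C10) into a ring-A enone (C4=O, C5=C10) and a 2-silyloxydiene C6=C7–C8(OSi)=C9 that carries the side chain; the enol oxygen on C8 stands in for C17 during the key step.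
- Enabling feature: the C2 oxygen of ring A is 1,3-cis to the C10–C9 bond, so one silicon atom can tie O2 to the C8 enol oxygen. The tether makes the cycloaddition intramolecular and sets C10 from C2; the C4 and C8 carbonyls then allow C5 and C9 to be equilibrated.
- Ring order: ring A first (ring-closing metathesis; C2 from ethyl (S)-4-chloro-3-hydroxybutanoate), then ring B in the key step together with a temporary eight-membered siloxane ring that is hydrolysed in the next step.

Key step: step 10

Remark: bicyclic compounds are named with labdane numbering (ring A: C1–C5 and C10; ring B: C5–C10; C17 on C8; C18 (α) and C19 (β) on C4; C20 on C10; side chain C11–C16 on C9); β is the face of C20, and 5α-H, 9α-H, 10β-methyl apply unless stated.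
Assumption: under equilibrating conditions the 4,8-diketone 17 should prefer the trans ring fusion and the equatorial (9β) side chain; step 11 relies on this.

**Ring A fragment**

Step 1
Reactants: 1 ethyl (S)-4-chloro-3-hydroxybutanoate
Product: 3 ethyl (R)-3-hydroxy-5-methylhex-5-enoate, via ethyl (S)-3,4-epoxybutanoate 2 (not isolated)
Conditions: CH2=C(CH3)MgBr (2.3 equiv), CuI (10 mol%), THF, −40 to 0 °C; aq. NH4Cl
Reagents that add atoms: isopropenylmagnesium bromide, C=C(C)[Mg]Br
Why: Copper-catalysed Grignard opening of an epoxide: the first equivalent of Grignard reagent turns the chlorohydrin into its magnesium alkoxide, which closes to epoxide 2, and the isopropenyl group then opens 2 at the unsubstituted carbon, so the carbinol carbon is never touched and keeps its configuration (the descriptor changes from S to R only through the priority change).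

Step 2
Reactants: 3 ethyl (R)-3-hydroxy-5-methylhex-5-enoate
Product: 4 (R)-3-hydroxy-N-methoxy-N,5-dimethylhex-5-enamide
Conditions: MeNH(OMe)·HCl, iPrMgCl, THF, −20 °C
Reagents that add atoms: N,O-dimethylhydroxylamine hydrochloride, CNOC.Cl
Why: Aminolysis of the ester by the chloromagnesium amide of N,O-dimethylhydroxylamine gives the Weinreb amide without protecting the alcohol and without touching the stereocentre.

Step 3
Reactants: 4 (R)-3-hydroxy-N-methoxy-N,5-dimethylhex-5-enamide
Product: 5 (R)-N-methoxy-N,5-dimethyl-3-(triethylsilyloxy)hex-5-enamide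
Conditions: Et3SiCl, imidazole, CH2Cl2, 0 °C
Reagents that add atoms: chlorotriethylsilane, CC[Si](CC)(CC)Cl
Why: Standard silylation of the secondary alcohol, needed so that the β-hydroxy vinyl ketone of the next step cannot close by oxa-Michael addition.

Step 4
Reactants: 5 (R)-N-methoxy-N,5-dimethyl-3-(triethylsilyloxy)hex-5-enamide
Product: 6 (R)-7-methyl-5-(triethylsilyloxy)octa-1,7-dien-3-one
Conditions: CH2=CHMgBr, THF, −78 to 0 °C; cold aq. HCl quench
Reagents that add atoms: vinylmagnesium bromide, C=C[Mg]Br
Why: Weinreb ketone synthesis, in which the chelated tetrahedral intermediate stops at the ketone stage and the vinyl ketone is released only on the cold acidic quench.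

Step 5
Reactants: 6 (R)-7-methyl-5-(triethylsilyloxy)octa-1,7-dien-3-one
Product: 7 (R)-3-methyl-5-(triethylsilyloxy)cyclohex-2-en-1-one
Conditions: second-generation Grubbs catalyst (H2IMes)(PCy3)Cl2Ru=CHPh (3 mol%), CH2Cl2, 40 °C
Reagents that add atoms: none
Why: Ring-closing metathesis between the vinyl ketone and the 1,1-disubstituted alkene forms the trisubstituted cyclohexenone of ring A (C5=C10) with loss of ethene, a well-used way to 3-methylcyclohex-2-enones.

Step 6
Reactants: 7 (R)-3-methyl-5-(triethylsilyloxy)cyclohex-2-en-1-one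
Product: 8 (R)-5-hydroxy-3-methylcyclohex-2-en-1-one
Conditions: AcOH/THF/H2O (3:1:1), rt
Reagents that add atoms: none
Why: Mild acidic hydrolysis of the triethylsilyl ether frees the C2 hydroxyl without dehydrating the β-hydroxy enone, which base would threaten.

**Diene fragment**

Step 7
Reactants: 9 hex-5-ynoic acid
Product: 11 N-methoxy-N-methylhex-5-ynamide, via 1-(imidazol-1-yl)hex-5-yn-1-one 10 (not isolated)
Conditions: 1,1'-carbonyldiimidazole, CH2Cl2, rt; then MeNH(OMe)·HCl
Reagents that add atoms: 1,1'-carbonyldiimidazole, O=C(n1ccnc1)n1ccnc1 (imidazolyl group of 10 only); N,O-dimethylhydroxylamine hydrochloride, CNOC.Cl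
Why: Activation of the carboxylic acid as its acyl imidazolide followed by aminolysis is a standard Weinreb amide synthesis that tolerates the terminal alkyne.

Step 8
Reactants: 11 N-methoxy-N-methylhex-5-ynamide
Product: 12 oct-1-en-7-yn-3-one
Conditions: CH2=CHMgBr (2.3 equiv), THF, −78 to 0 °C; cold aq. HCl quench
Reagents that add atoms: vinylmagnesium bromide, C=C[Mg]Br
Why: Weinreb ketone synthesis, in which one extra equivalent of Grignard reagent is consumed by the alkyne C–H and the acetylide is reprotonated on work-up.

**Union, key step and equilibration**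

Step 9
Reactants: 8 (R)-5-hydroxy-3-methylcyclohex-2-en-1-one; 12 oct-1-en-7-yn-3-one
Product: 14 (R)-3-methyl-5-{[(3Z)-octa-1,3-dien-7-yn-3-yloxy]di(propan-2-yl)silyloxy}cyclohex-2-en-1-one, via alkoxysilyl triflate 13 (not isolated)
Conditions: iPr2Si(OTf)2, 2,6-lutidine, CH2Cl2, −78 °C; then 12, Et3N, −78 to 0 °C
Reagents that add atoms: di(propan-2-yl)silyl bis(trifluoromethanesulfonate), CC(C)[Si](OS(=O)(=O)C(F)(F)F)(OS(=O)(=O)C(F)(F)F)C(C)C
Why: Stepwise assembly of an unsymmetrical bis(oxy)silane: the alcohol of 8 displaces one triflate of the silyl bis(triflate) at low temperature and the remaining silyl triflate, with Et3N, enolises ketone 12 on its only enolisable side (soft enolisation), which should give mainly the Z silyl dienol ether.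

Step 10
Reactants: 14 (R)-3-methyl-5-{[(3Z)-octa-1,3-dien-7-yn-3-yloxy]di(propan-2-yl)silyloxy}cyclohex-2-en-1-one
Product: 15 cis-fused cycloadduct: 15,16,17,18,19-pentanorlabd-7-en-13-yn-4-one with 5β-H and 9β-H (side chain α), whose 2α oxygen and C8 enol oxygen are bridged by Si(iPr)2
Conditions: PhMe (0.005 M), BHT, 2,6-di-tert-butyl-4-methylpyridine (10 mol%), 160 °C, sealed tube
Reagents that add atoms: none
Why: Proposed new method: on heating, 14 should undergo an intramolecular [4+2] cycloaddition between its electron-rich 2-silyloxydiene (C6=C7–C8(OSi)=C9, largest HOMO coefficient at C9) and the enone C5=C10–C4=O (largest LUMO coefficient at the β-carbon C10) through an asynchronous concerted transition state in which the C9–C10 bond is ahead and the C5–C6 bond completes ring B. The closest known reaction types are the type 2 intramolecular Diels–Alder reaction run through a disposable bis(oxy)silane tether and the Diels–Alder reaction of 2-silyloxydienes with 3-methylcyclohex-2-enones that builds an angular-methyl quaternary carbon; what is new is their combination, with the tether silicon carried on the dienol oxygen and a β,β-disubstituted cyclic enone as dienophile. Ring B closes as a six-membered carbocycle by suprafacial [4+2] addition on both partners, and the same C9–C10 bond closes the eight-membered ring C8–O–Si–O–C2–C1–C10–C9, so that the product is a bridged bicyclo[5.3.1] bridgehead silyl enol ether (C7=C8) fused to ring A, a ring size at which such bridgehead alkenes form readily. C10 is controlled by the tether, because the diene can reach only the ring-A face that carries O2, so C9 enters cis to O2 and the C10 methyl ends trans to it as in the target; C5 receives C6 on the same face (cis fusion) and C9 follows from the Z dienol ether in the endo arrangement forced by the tether, and both of these centres are left for the equilibration of step 11, where each is alpha to a ketone. The step needs regioselectivity (C9 to C10 and C6 to C5), which the short tether to C2 and the matched polarisation of diene and enone secure, and it needs the diene to spare the terminal alkyne and other molecules of 14, which the unactivated alkyne and high dilution secure.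

Step 11
Reactants: 15 cis-fused silicon-bridged cycloadduct
Product: 17 2α-hydroxy-15,16,17,18,19-pentanorlabd-13-yne-4,8-dione (trans-fused; side chain 9β), via cis-fused 9-epi diketone 16 (not isolated)
Conditions: 2 M aq. HCl/THF (1:3), rt
Reagents that add atoms: none
Why: Acid hydrolysis of the silyl enol ether and the silyl ether frees the C8 and C4 ketones and the C2 alcohol, and continued acid-catalysed enolisation toward the more substituted carbons C5 and C9 should equilibrate both centres to the trans-fused diketone with the equatorial 9β side chain, favoured because the C4 and C8 carbonyls remove two of the four 1,3-diaxial contacts of the C10 methyl and an axial C9 substituent would meet H5 and H7.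

**Ring B and C4 elaboration**

Step 12
Reactants: 17 2α-hydroxy-15,16,17,18,19-pentanorlabd-13-yne-4,8-dione
Product: 18 2α-(triisopropylsilyloxy)-15,16,17,18,19-pentanorlabd-13-yne-4,8-dione
Conditions: iPr3SiOTf, 2,6-lutidine, CH2Cl2, −78 to 0 °C
Reagents that add atoms: tri(propan-2-yl)silyl trifluoromethanesulfonate, CC(C)[Si](OS(=O)(=O)C(F)(F)F)(C(C)C)C(C)C
Why: Silylation with the silyl triflate and a hindered pyridine base protects the C2 alcohol as a bulky ether that survives the later base, acid, organometallic and hydride steps and shields C3 in the next step.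

Step 13
Reactants: 18 2α-(triisopropylsilyloxy)-15,16,17,18,19-pentanorlabd-13-yne-4,8-dione
Product: 19 4-oxo-2α-(triisopropylsilyloxy)-15,16,17,18,19-pentanorlabd-7-en-13-yn-8-yl trifluoromethanesulfonate
Conditions: KN(SiMe3)2 (2.1 equiv), THF, −78 °C; then PhNTf2
Reagents that add atoms: N-phenylbis(trifluoromethanesulfonimide), O=S(=O)(N(c1ccccc1)S(=O)(=O)C(F)(F)F)C(F)(F)F
Why: Kinetic deprotonation by the hindered amide base should take place at the unhindered C7 methylene rather than at C3, which is screened by the neighbouring triisopropylsilyloxy group, or at the methines C5 and C9, and O-triflation of the potassium enolate gives the C7=C8 enol triflate with all stereocentres untouched; the second equivalent of base covers the alkyne C–H.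

Step 14
Reactants: 19 C7=C8 enol triflate
Product: 20 2α-(triisopropylsilyloxy)-15,16,18,19-tetranorlabd-7-en-13-yn-4-one
Conditions: Me4Sn, Pd(PPh3)4 (5 mol%), LiCl, DMF, 60 °C
Reagents that add atoms: tetramethylstannane, C[Sn](C)(C)C
Why: Stille coupling of an enol triflate with tetramethylstannane (oxidative addition, chloride-assisted transmetalation, reductive elimination) installs C17 on the preformed C7=C8 double bond under neutral conditions that spare the ketone, the β-silyloxy group and the alkyne.

Step 15
Reactants: 20 2α-(triisopropylsilyloxy)-15,16,18,19-tetranorlabd-7-en-13-yn-4-one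
Product: 21 19-methoxy-2α-(triisopropylsilyloxy)-15,16,18-trinorlabda-4(19),7-dien-13-yne (E/Z mixture at the enol ether)
Conditions: Ph3P(CH2OMe)Cl, KN(SiMe3)2, THF, 0 °C to rt
Reagents that add atoms: (methoxymethyl)triphenylphosphonium chloride, COC[P+](c1ccccc1)(c1ccccc1)c1ccccc1.[Cl-]
Why: Wittig methoxymethylenation of the only remaining ketone adds C19 as an enol ether, with excess ylide compensating for reversible deprotonation of the alkyne.

Step 16
Reactants: 21 C4 methoxymethylidene compound
Product: 22 2α-(triisopropylsilyloxy)-15,16,18-trinorlabd-7-en-13-yn-19-al (C4 epimers)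
Conditions: 2 M aq. HCl/THF, rt
Reagents that add atoms: water, O
Why: Acid hydrolysis of the enol ether (protonation at C4, hydration of the oxocarbenium ion, loss of methanol) gives the C19 aldehyde, whose C4 configuration is irrelevant because C4 is enolised in the next step.

Step 17
Reactants: 22 C19 aldehyde (C4 epimers)
Product: 23 2α-(triisopropylsilyloxy)-15,16-dinorlabd-7-en-13-yn-19-al (4α-methyl, 4β-formyl)
Conditions: KOtBu, MeI, THF/tBuOH, 0 °C
Reagents that add atoms: iodomethane, CI
Why: Alkylation of the exocyclic aldehyde enolate: iodomethane should approach C4 from the equatorial α direction because the axial β direction is blocked by the 1,3-diaxial C10 methyl group, which sets the quaternary centre with the new methyl α (C18) and the formyl group β (C19), and the weak alkoxide base leaves the alkyne C–H alone.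

Step 18
Reactants: 23 2α-(triisopropylsilyloxy)-15,16-dinorlabd-7-en-13-yn-19-al
Product: 24 2α-(triisopropylsilyloxy)-15,16-dinorlabd-7-en-13-yn-19-ol
Conditions: NaBH4, MeOH, 0 °C
Reagents that add atoms: none
Why: Borohydride reduction of the non-enolisable aldehyde gives the neopentyl C19 alcohol without touching the alkene or the alkyne.

**Side chain and end game**

Step 19
Reactants: 24 2α-(triisopropylsilyloxy)-15,16-dinorlabd-7-en-13-yn-19-ol
Product: 26 2α-(triisopropylsilyloxy)labda-7,13E-diene-15,19-diol, via alkenyldimethylalane 25 (not isolated)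
Conditions: AlMe3 (4 equiv), Cp2ZrCl2 (0.25 equiv), CH2Cl2, 0 °C to rt; evaporate; n-BuLi, THF, −78 °C; (CH2O)n, to rt
Reagents that add atoms: trimethylaluminium, C[Al](C)C; formaldehyde (as paraformaldehyde), C=O
Why: Negishi carboalumination: zirconocene-catalysed syn addition of a methyl–aluminium bond across the terminal alkyne puts the methyl on C13 and aluminium on C14, and the derived alkenylalanate is trapped by formaldehyde with retention, which fixes the 13E geometry, while the trisubstituted ring alkene is inert and the C19 hydroxyl is carried as its aluminium alkoxide.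

Step 20
Reactants: 26 2α-(triisopropylsilyloxy)labda-7,13E-diene-15,19-diol
Product: 27 19-hydroxy-2α-(triisopropylsilyloxy)labda-7,13E-dien-15-yl methyl butanedioate
Conditions: MeO2CCH2CH2COCl (1.05 equiv), pyridine, CH2Cl2, −40 °C
Reagents that add atoms: methyl 4-chloro-4-oxobutanoate, COC(=O)CCC(=O)Cl
Why: Acylation under kinetic control, in which the unhindered allylic primary C15 hydroxyl should react far faster than the axial neopentyl C19 hydroxyl, which is flanked by a quaternary carbon and is 1,3-diaxial to C20.

Step 21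
Reactants: 27 19-hydroxy-2α-(triisopropylsilyloxy)labda-7,13E-dien-15-yl methyl butanedioate
Product: 28 19-(3-methylbutanoyloxy)-2α-(triisopropylsilyloxy)labda-7,13E-dien-15-yl methyl butanedioate
Conditions: iPrCH2COCl, Et3N, DMAP (cat.), CH2Cl2, rt
Reagents that add atoms: 3-methylbutanoyl chloride, CC(C)CC(=O)Cl
Why: Acyl transfer catalysed by DMAP through the acylpyridinium ion esterifies the remaining hindered primary alcohol.

Step 22
Reactants: 28 19-(3-methylbutanoyloxy)-2α-(triisopropylsilyloxy)labda-7,13E-dien-15-yl methyl butanedioate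
Product: 29 2α-hydroxy-19-(3-methylbutanoyloxy)labda-7,13E-dien-15-yl methyl butanedioate (CNP0118741.1)
Conditions: HF·pyridine, THF, 0 °C to rt
Reagents that add atoms: none
Why: Fluoride cleaves the silicon–oxygen bond of the silyl ether under mildly acidic conditions that leave the three esters and both alkenes untouched, releasing the 2α alcohol of the target.

**Compound list**
1 | ethyl (S)-4-chloro-3-hydroxybutanoate | CCOC(=O)C[C@H](O)CCl | starting material
2 | ethyl (S)-3,4-epoxybutanoate | CCOC(=O)C[C@H]1CO1 | intermediate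
3 | ethyl (R)-3-hydroxy-5-methylhex-5-enoate | CCOC(=O)C[C@H](O)CC(C)=C | intermediate
4 | (R)-3-hydroxy-N-methoxy-N,5-dimethylhex-5-enamide | CON(C)C(=O)C[C@H](O)CC(C)=C | intermediate
5 | (R)-N-methoxy-N,5-dimethyl-3-(triethylsilyloxy)hex-5-enamide | CON(C)C(=O)C[C@H](O[Si](CC)(CC)CC)CC(C)=C | intermediate
6 | (R)-7-methyl-5-(triethylsilyloxy)octa-1,7-dien-3-one | C=CC(=O)C[C@H](O[Si](CC)(CC)CC)CC(C)=C | intermediate
7 | (R)-3-methyl-5-(triethylsilyloxy)cyclohex-2-en-1-one | O=C1C[C@H](O[Si](CC)(CC)CC)CC(C)=C1 | intermediate
8 | (R)-5-hydroxy-3-methylcyclohex-2-en-1-one | O=C1C[C@H](O)CC(C)=C1 | intermediate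
9 | hex-5-ynoic acid | C#CCCCC(=O)O | starting material
10 | 1-(imidazol-1-yl)hex-5-yn-1-one | C#CCCCC(=O)n1ccnc1 | intermediate
11 | N-methoxy-N-methylhex-5-ynamide | C#CCCCC(=O)N(C)OC | intermediate
12 | oct-1-en-7-yn-3-one | C#CCCCC(=O)C=C | intermediate
13 | (R)-[(5-methyl-3-oxocyclohex-4-en-1-yl)oxy]di(propan-2-yl)silyl trifluoromethanesulfonate | O=C1C[C@H](O[Si](C(C)C)(C(C)C)OS(=O)(=O)C(F)(F)F)CC(C)=C1 | intermediate
14 | (R)-3-methyl-5-{[(3Z)-octa-1,3-dien-7-yn-3-yloxy]di(propan-2-yl)silyloxy}cyclohex-2-en-1-one | O=C1C[C@H](O[Si](C(C)C)(C(C)C)O/C(C=C)=C\CCC#C)CC(C)=C1 | intermediate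
15 | cis-fused cycloadduct: 15,16,17,18,19-pentanorlabd-7-en-13-yn-4-one, 5β-H, 9β-H, with 2α-O and 8-O bridged by Si(iPr)2 | C#CCC[C@@H]1C3=CC[C@@H]2C(=O)C[C@@H](C[C@]12C)O[Si](C(C)C)(C(C)C)O3 | intermediate
16 | 2α-hydroxy-15,16,17,18,19-pentanorlabd-13-yne-4,8-dione, 5β-H, 9β-H (cis-fused 9-epi diketone) | C#CCC[C@@H]1C(=O)CC[C@@H]2C(=O)C[C@H](O)C[C@]12C | intermediate
17 | 2α-hydroxy-15,16,17,18,19-pentanorlabd-13-yne-4,8-dione (trans-fused, side chain 9β) | C#CCC[C@H]1C(=O)CC[C@H]2C(=O)C[C@H](O)C[C@]12C | intermediate
18 | 2α-(triisopropylsilyloxy)-15,16,17,18,19-pentanorlabd-13-yne-4,8-dione | C#CCC[C@H]1C(=O)CC[C@H]2C(=O)C[C@H](O[Si](C(C)C)(C(C)C)C(C)C)C[C@]12C | intermediate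
19 | 4-oxo-2α-(triisopropylsilyloxy)-15,16,17,18,19-pentanorlabd-7-en-13-yn-8-yl trifluoromethanesulfonate | C#CCC[C@H]1C(OS(=O)(=O)C(F)(F)F)=CC[C@H]2C(=O)C[C@H](O[Si](C(C)C)(C(C)C)C(C)C)C[C@]12C | intermediate
20 | 2α-(triisopropylsilyloxy)-15,16,18,19-tetranorlabd-7-en-13-yn-4-one | C#CCC[C@H]1C(C)=CC[C@H]2C(=O)C[C@H](O[Si](C(C)C)(C(C)C)C(C)C)C[C@]12C | intermediate
21 | 19-methoxy-2α-(triisopropylsilyloxy)-15,16,18-trinorlabda-4(19),7-dien-13-yne (E/Z mixture) | C#CCC[C@H]1C(C)=CC[C@H]2C(=COC)C[C@H](O[Si](C(C)C)(C(C)C)C(C)C)C[C@]12C | intermediate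
22 | 2α-(triisopropylsilyloxy)-15,16,18-trinorlabd-7-en-13-yn-19-al (C4 epimers) | C#CCC[C@H]1C(C)=CC[C@H]2C(C=O)C[C@H](O[Si](C(C)C)(C(C)C)C(C)C)C[C@]12C | intermediate
23 | 2α-(triisopropylsilyloxy)-15,16-dinorlabd-7-en-13-yn-19-al | C#CCC[C@H]1C(C)=CC[C@H]2[C@@](C)(C=O)C[C@H](O[Si](C(C)C)(C(C)C)C(C)C)C[C@]12C | intermediate
24 | 2α-(triisopropylsilyloxy)-15,16-dinorlabd-7-en-13-yn-19-ol | C#CCC[C@H]1C(C)=CC[C@H]2[C@@](C)(CO)C[C@H](O[Si](C(C)C)(C(C)C)C(C)C)C[C@]12C | intermediate
25 | (13E)-14-(dimethylalumanyl)-2α-(triisopropylsilyloxy)-15-norlabda-7,13-dien-19-ol, O-dimethylaluminium alkoxide | C[Al](C)/C=C(\C)CC[C@H]1C(C)=CC[C@H]2[C@@](C)(CO[Al](C)C)C[C@H](O[Si](C(C)C)(C(C)C)C(C)C)C[C@]12C | intermediate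
26 | 2α-(triisopropylsilyloxy)labda-7,13E-diene-15,19-diol | OC/C=C(\C)CC[C@H]1C(C)=CC[C@H]2[C@@](C)(CO)C[C@H](O[Si](C(C)C)(C(C)C)C(C)C)C[C@]12C | intermediate
27 | 19-hydroxy-2α-(triisopropylsilyloxy)labda-7,13E-dien-15-yl methyl butanedioate | COC(=O)CCC(=O)OC/C=C(\C)CC[C@H]1C(C)=CC[C@H]2[C@@](C)(CO)C[C@H](O[Si](C(C)C)(C(C)C)C(C)C)C[C@]12C | intermediate
28 | 19-(3-methylbutanoyloxy)-2α-(triisopropylsilyloxy)labda-7,13E-dien-15-yl methyl butanedioate | COC(=O)CCC(=O)OC/C=C(\C)CC[C@H]1C(C)=CC[C@H]2[C@@](C)(COC(=O)CC(C)C)C[C@H](O[Si](C(C)C)(C(C)C)C(C)C)C[C@]12C | intermediate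
29 | 2α-hydroxy-19-(3-methylbutanoyloxy)labda-7,13E-dien-15-yl methyl butanedioate (CNP0118741.1) | COC(=O)CCC(=O)OC/C=C(\C)CC[C@H]1C(C)=CC[C@H]2[C@@](C)(COC(=O)CC(C)C)C[C@H](O)C[C@]12C | target

**Step count and risks**
Total step count: 22. Longest linear sequence: 20 steps (steps 1–6, then 9–22).

Most likely to fail, first: step 10 (proposed new method). The cycloaddition may be too slow at the hindered β,β-disubstituted enone, so that cleavage of the silyl dienol ether by adventitious acid, or oligomerisation, takes over before ring B closes. The fallback uses known polar chemistry on the same precursor and still closes ring B at C5–C6. It sets out from 14: TiCl4 in CH2Cl2 at −78 °C should bring about an intramolecular Mukaiyama–Michael addition (C9 to C10, still delivered on the O2 face by the tether); after aqueous work-up this gives the open-chain diketone 5-hydroxy-3-methyl-3-(3-oxooct-1-en-7-yn-4-yl)cyclohexan-1-one F1. Cs2CO3 in MeCN should then add the C5 enolate of the ring ketone to the vinyl ketone terminus C6 (intramolecular Michael addition) and equilibrate C5 and C9, so that the route is rejoined at 17.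

Second: step 11. Under the acid needed for equilibration the β-hydroxy ketone (C2–OH, C4=O) may lose water, and equilibration at C9 may stop short. The fallback sets out from 15: Bu4NF buffered with AcOH in THF at 0 °C cleaves both Si–O bonds without mineral acid, and the cis-fused diketone 16 is isolated. iPr3SiOTf/2,6-lutidine converts it into the cis-fused 9-epi silyl ether 2α-(triisopropylsilyloxy)-15,16,17,18,19-pentanorlabd-13-yne-4,8-dione (5β-H, 9β-H) F2, and DBU in toluene then equilibrates C5 and C9 on a substrate that can no longer dehydrate, rejoining the route at 18.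

Third: step 13. The kinetic enolisation may not discriminate well enough between the two α-methylene groups (C7 and C3) of a nearly symmetric diketone, and a C3 enolate could expel the silyloxy group. The fallback sets out from 17 and removes the choice by using the free C2 hydroxyl:
- Me4NBH(OAc)3 in MeCN/AcOH (Evans–Saksena reduction, intramolecular hydride delivery) should reduce only the β-hydroxy ketone at C4, giving 2α,4β-dihydroxy-15,16,17,18,19-pentanorlabd-13-yn-8-one F3.
- iPr3SiOTf (1 equiv) should silylate the equatorial C2 hydroxyl and leave the axial C4 hydroxyl, which is 1,3-diaxial to C20, giving 4β-hydroxy-2α-(triisopropylsilyloxy)-15,16,17,18,19-pentanorlabd-13-yn-8-one F4.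
- KN(SiMe3)2/PhNTf2 on the single ketone gives 4β-hydroxy-2α-(triisopropylsilyloxy)-15,16,17,18,19-pentanorlabd-7-en-13-yn-8-yl trifluoromethanesulfonate F5.
- Stille methylation gives 2α-(triisopropylsilyloxy)-15,16,18,19-tetranorlabd-7-en-13-yn-4β-ol F6, and Dess–Martin oxidation of the C4 alcohol rejoins the route at 20.

Further compounds
F1 | step 10 | 5-hydroxy-3-methyl-3-(3-oxooct-1-en-7-yn-4-yl)cyclohexan-1-one (ring carbons configured as C10 and C2 of 17; side-chain carbon as epimer mixture) | C#CCCC(C(=O)C=C)[C@]1(C)CC(=O)C[C@H](O)C1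
F2 | step 11 | 2α-(triisopropylsilyloxy)-15,16,17,18,19-pentanorlabd-13-yne-4,8-dione, 5β-H, 9β-H | C#CCC[C@@H]1C(=O)CC[C@@H]2C(=O)C[C@H](O[Si](C(C)C)(C(C)C)C(C)C)C[C@]12C
F3 | step 13 | 2α,4β-dihydroxy-15,16,17,18,19-pentanorlabd-13-yn-8-one | C#CCC[C@H]1C(=O)CC[C@H]2[C@@H](O)C[C@H](O)C[C@]12C
F4 | step 13 | 4β-hydroxy-2α-(triisopropylsilyloxy)-15,16,17,18,19-pentanorlabd-13-yn-8-one | C#CCC[C@H]1C(=O)CC[C@H]2[C@@H](O)C[C@H](O[Si](C(C)C)(C(C)C)C(C)C)C[C@]12C
F5 | step 13 | 4β-hydroxy-2α-(triisopropylsilyloxy)-15,16,17,18,19-pentanorlabd-7-en-13-yn-8-yl trifluoromethanesulfonate | C#CCC[C@H]1C(OS(=O)(=O)C(F)(F)F)=CC[C@H]2[C@@H](O)C[C@H](O[Si](C(C)C)(C(C)C)C(C)C)C[C@]12C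
F6 | step 13 | 2α-(triisopropylsilyloxy)-15,16,18,19-tetranorlabd-7-en-13-yn-4β-ol | C#CCC[C@H]1C(C)=CC[C@H]2[C@@H](O)C[C@H](O[Si](C(C)C)(C(C)C)C(C)C)C[C@]12C
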